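The numbers of this flask are invented; the rest is arithmetic.

After the feed has ended, free nucleophile less two for each electrophile still left holds still in south, since each electrophile that reacts takes one nucleophile into product and hands its acid to a second, and the balance constant times nucleophile, 1200, stands far above one.

    nucleophile + acid set free ⇌ protonated nucleophile, settled at all times (K1 = 60000 M⁻¹)
    electrophile + nucleophile → acid set free + product (k2 = 2.0 M⁻¹ min⁻¹)
    nucleophile + protic impurity → quenched reagent (k3 = 220 M⁻¹ min⁻¹)

| setting | south | east | north-east |
|---|---|---|---|
| electrophile | 0.010 M (fed, over 20 min) | 0.010 M (fed, over 20 min) | 0.010 M (fed, over 20 min) |
| nucleophile | 0.0200 M | 0.0300 M | 0.0450 M |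
| protic impurity | 0.500 mM | 0.500 mM | 0.500 mM |
| time | 40 min | 40 min | 40 min |

- part of the electrophile that has reacted at the end, south
- part of the electrophile that has reacted at the end, east
- part of the electrophile that has reacted at the end, north-east
- what raising the concentration of nucleophile from its lowest to its highest value here does to the part of the electrophile that has reacted (changes below 5 percentage points count as none) (it falls / it rises / no change)

The quantity carried through this flask is the margin, −0.500 mM in south: nucleophile charged, less protic impurity, less two for each electrophile charged. The protic impurity is counted off at the start, for its half-life with nucleophile held at its charge, 0.158 min in south, is shorter than the feed. East has a margin of 9.50 mM and north-east 24.5 mM. The negative margin makes nucleophile the limiting reagent in south: with the acid bound, its charge pays for 97.5% of the electrophile, and the curve of south runs toward that level.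

The reckoning by hand draws that curve. The reacted part of south leaves zero with a flat slope, since electrophile must first arrive, at 0.500 mM min⁻¹. A first pass with free nucleophile unchanged gives 3.06 mM reacted by the end of the feed. Lowering the mean free nucleophile by that amount gives a pseudo-first-order constant of 0.0329 min⁻¹, and so 7.33 mM of electrophile at the knee, where the feed stops. Past the knee, free nucleophile over electrophile left is multiplied by e to the power of rate constant times margin times time, and electrophile left is the margin over that ratio less two. In south the ratio starts at 1.93 and the factor over the remaining 20.0 min is 0.980, which gives 53.0% reacted. East, with 6.28 mM at its knee, reaches 69.7%. North-east, with 5.05 mM, reaches 84.9%, a rise that exceeds the 5 percentage points mark.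

The forecast gave 53%, 70% and 85% and said it rises, on this ground: “each turnover costs two nucleophiles and the free pool shrinks as the reaction goes on”.

The flasks give 53.1%, 69.6% and 84.8%; the part reacted: it rises, by 32 points. East ends with 51.9% of its nucleophile free and 30% of its electrophile left, and free nucleophile less two for each electrophile comes to 9.51 mM, against its margin of 9.50 mM. The neighbour of north-east with 0.011 M of nucleophile has a margin of −9.50 mM; its knee reckons at 8.45 mM and its end at 32.2% reacted, and that flask gives 32.3%.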